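**Retrosynthetic overview** (oxane ring: O1, C2–C6; cyclohexane: C1'–C6', with Br on C3' and Cl/Me on C4')
1. 20 ⇐ 19 by Petasis methylenation of the lactone carbonyl C2; 19 ⇐ 16 by trans-diaxial chlorohydrin formation, OH→Br exchange and a stereoconvergent 1,2-halogen interchange (sets C3' and C4').
2. 16 ⇐ 15 by 6-endo bromolactonisation of the prenyl group (closes the oxane, sets C5); 15 ⇐ 13 ⇐ 11 by fluoride removal of the silicon tether after convex-face prenylation of the bicyclic ester enolate (sets C3 from C1').
3. 11 ⇐ 10 ⇐ 9: a silicon-tethered intramolecular Diels–Alder reaction forms the C1'–C6' and C4'–C5' bonds (the tethered vinyl group becomes C6'–C5'), then SE2' protodesilylation places the alkene at C3'=C4'.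
4. Enabling feature: the hydroxyl oxygen on C3 of the oxane sits on the carbon bonded to C1' of the cyclohexane, so an O–SiMe2–CH=CH2 tether (temporary 1-oxa-2-silacyclopentane) reaches C1', while C1' and C4' are the 1,4-termini of a diene whose C4' end carries the methyl group and a silyl group.
5. Ring order: cyclohexene together with the temporary oxasilolane (step 6), then the oxane as δ-lactone (step 10), then the exocyclic enol ether (step 13); 9 ⇐ 7 ⇐ 6 ⇐ 4 + 5, 4 ⇐ 1 + 2.

Key step: step 6

Remark: the catalyst of step 4 is assumed to be the enantiomer that delivers the (R)-carbinol, and 10 is drawn as the cis-fused adduct, whose ring-fusion epimer at C7a would converge in step 9.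

Step 1
Reactants: 1 but-2-yn-1-ol; 2 dimethyl(phenyl)silane
Product: 3 (2E)-3-[dimethyl(phenyl)silyl]but-2-en-1-ol
Conditions: PtCl2 (1 mol %), XPhos (2 mol %), THF, 50 °C
Reagents that add atoms: none
Why: Platinum-catalysed hydrosilylation of a propargylic alcohol is a syn addition that places silicon on the alkyne carbon remote from oxygen, which should give the (E)-vinylsilane with the methyl group cis to the carbinol carbon.

Step 2
Reactants: 3 (2E)-3-[dimethyl(phenyl)silyl]but-2-en-1-ol
Product: 4 (2E)-3-[dimethyl(phenyl)silyl]but-2-enal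
Conditions: MnO2 (activated, excess), CH2Cl2, rt
Reagents that add atoms: none
Why: Activated MnO2 oxidises the allylic alcohol to the enal (allylic oxidation) without touching the vinylsilane or its geometry.

Step 3
Reactants: 4 (2E)-3-[dimethyl(phenyl)silyl]but-2-enal; 5 ethyl 2-oxo-3-(triphenyl-λ5-phosphanylidene)propanoate
Product: 6 ethyl (3E,5E)-6-[dimethyl(phenyl)silyl]-2-oxohepta-3,5-dienoate
Conditions: CH2Cl2, 40 °C
Reagents that add atoms: none
Why: Wittig olefination with the stabilised keto ylide should give the (E)-alkene and so the (3E,5E)-2-oxodienoate directly.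

Step 4
Reactants: 6 ethyl (3E,5E)-6-[dimethyl(phenyl)silyl]-2-oxohepta-3,5-dienoate
Product: 7 ethyl (2R,3E,5E)-6-[dimethyl(phenyl)silyl]-2-hydroxyhepta-3,5-dienoate
Conditions: RuCl(TsDPEN)(p-cymene) (1 mol %; ligand enantiomer chosen to give 7), HCO2H/Et3N 5:2, CH2Cl2, 0 °C
Reagents that add atoms: none
Why: Noyori–Ikariya asymmetric transfer hydrogenation reduces the activated keto group of a 2-oxoalk-3-enoate in the 1,2 sense, and the catalyst sets the (R)-carbinol centre that will steer the cycloaddition.

Step 5
Reactants: 7 ethyl (2R,3E,5E)-6-[dimethyl(phenyl)silyl]-2-hydroxyhepta-3,5-dienoate; 8 chloro(ethenyl)dimethylsilane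
Product: 9 ethyl (2R,3E,5E)-6-[dimethyl(phenyl)silyl]-2-{[ethenyl(dimethyl)silyl]oxy}hepta-3,5-dienoate
Conditions: imidazole, CH2Cl2, 0 °C to rt
Reagents that add atoms: none
Why: Silylation of the secondary alcohol with the vinylchlorosilane (silyl ether formation) attaches the two-carbon dienophile to the oxygen that ends as the tertiary hydroxyl of the target.

Step 6
Reactants: 9 ethyl (2R,3E,5E)-6-[dimethyl(phenyl)silyl]-2-{[ethenyl(dimethyl)silyl]oxy}hepta-3,5-dienoate
Product: 10 ethyl (3R,3aS,6R,7aS)-6-[dimethyl(phenyl)silyl]-1,1,6-trimethyl-1,3,3a,6,7,7a-hexahydro-2,1-benzoxasilole-3-carboxylate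
Conditions: PhMe (0.01 M), BHT (cat.), sealed tube, 175 °C
Reagents that add atoms: none
Why: The step is a thermal, concerted, suprafacial intramolecular Diels–Alder reaction of type 1 in which the silicon-bound vinyl group adds across C3 and C6 of the dienoate, so that the C3a–C7a and C6–C7 bonds (C1'–C6' and C4'–C5' of the target) form together; the closest known reaction type is the temporary-silicon-connection Diels–Alder reaction of vinylsilyl ethers of dienols, where the vinylsilane is a tethered ethylene equivalent. The cyclohexene ring closes by [4+2] cycloaddition and the 1-oxa-2-silacyclopentane closes at the same time as a fused ring, because the three-atom C–O–Si tether joins the diene terminus to the proximal dienophile carbon (fused mode only). C3a is controlled by the C3 carbinol centre: in the transition state the C3–H bond eclipses the diene (allylic strain minimum), the silyloxy tether lies on the dienophile face and the ester points outward, so the dienophile should reach one diene face. C6 follows from the (5E) geometry (silyl group outside, hence cis to the C3 carbon on the new ring) and C7a from the cis ring fusion; both centres are erased in steps 7 and 9 and need no control. The step needs π-facial selectivity and periselectivity over the 1,5-hydrogen shift of the Z-methyl diene: the first is secured by the C3 stereocentre, the second by the entropic advantage of the short tether, and regiochemistry is fixed by the tether. The methyl- and silyl-substituted diene terminus is what later allows the cycloadduct alkene to be moved to the C3'=C4' position.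

Step 7
Reactants: 10 ethyl (3R,3aS,6R,7aS)-6-[dimethyl(phenyl)silyl]-1,1,6-trimethyl-1,3,3a,6,7,7a-hexahydro-2,1-benzoxasilole-3-carboxylate
Product: 11 ethyl (3R,3aS,7aS)-1,1,6-trimethyl-1,3,3a,4,7,7a-hexahydro-2,1-benzoxasilole-3-carboxylate
Conditions: CF3CO2H (2 equiv), CH2Cl2, 0 °C
Reagents that add atoms: none
Why: Acid-induced SE2' protodesilylation of the tertiary allylsilane protonates C4, the β-silyl cation loses silicon and the alkene moves to the trisubstituted C5=C6 position, which removes the C6 stereocentre and creates none.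

Step 8
Reactants: 11 ethyl (3R,3aS,7aS)-1,1,6-trimethyl-1,3,3a,4,7,7a-hexahydro-2,1-benzoxasilole-3-carboxylate; 12 1-bromo-3-methylbut-2-ene
Product: 13 ethyl (3S,3aS,7aS)-1,1,6-trimethyl-3-(3-methylbut-2-en-1-yl)-1,3,3a,4,7,7a-hexahydro-2,1-benzoxasilole-3-carboxylate
Conditions: LDA, THF, −78 °C; then 12, DMPU, −78 to −40 °C
Reagents that add atoms: none
Why: Alkylation of the lithium ester enolate with the allylic bromide should occur on the convex face of the bicycle, anti to the cyclohexene carbon C4 on the neighbouring ring-fusion atom C3a, so that the prenyl group enters cis to H-3a and the quaternary carbinol centre C3 is set from C3a.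

Step 9
Reactants: 13 ethyl (3S,3aS,7aS)-1,1,6-trimethyl-3-(3-methylbut-2-en-1-yl)-1,3,3a,4,7,7a-hexahydro-2,1-benzoxasilole-3-carboxylate
Product: 15 (2S)-2-hydroxy-5-methyl-2-[(1S)-4-methylcyclohex-3-en-1-yl]hex-4-enoic acid, via hydroxy ester 14 (not isolated)
Conditions: TBAF·3H2O (5 equiv), DMF, 80 °C; then LiOH, THF/H2O, 50 °C; aq. HCl work-up
Reagents that add atoms: lithium hydroxide, [Li+].[OH-]
Why: Fluoride opens the Si–O bond and the pentacoordinate silicate undergoes protodesilylation of the C7a–Si bond (known for temporary silicon tethers), which turns C7a into CH2 and frees the tertiary hydroxyl, and hydroxide then saponifies the ester without touching a stereocentre.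

Step 10
Reactants: 15 (2S)-2-hydroxy-5-methyl-2-[(1S)-4-methylcyclohex-3-en-1-yl]hex-4-enoic acid
Product: 16 (3S,5R)-5-bromo-3-hydroxy-6,6-dimethyl-3-[(1S)-4-methylcyclohex-3-en-1-yl]oxan-2-one
Conditions: NBS (1.05 equiv), MeCN, −30 °C, dark
Reagents that add atoms: N-bromosuccinimide, O=C1CCC(=O)N1Br
Why: Bromolactonisation with NBS is a 6-endo, Markovnikov, anti addition through a chair-like transition state with bromine and the cyclohexenyl group equatorial (hydroxyl axial), which sets C5 cis to the cyclohexenyl group, and the carboxyl-assisted prenyl alkene should react much faster than the ring alkene or the tertiary hydroxyl.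

Step 11
Reactants: 16 (3S,5R)-5-bromo-3-hydroxy-6,6-dimethyl-3-[(1S)-4-methylcyclohex-3-en-1-yl]oxan-2-one
Product: 17 (3S,5R)-5-bromo-3-[(1S,3R,4R)-3-chloro-4-hydroxy-4-methylcyclohexyl]-3-hydroxy-6,6-dimethyloxan-2-one
Conditions: trichloroisocyanuric acid (0.35 equiv), acetone/H2O 4:1, 0 °C
Reagents that add atoms: trichloroisocyanuric acid, O=C1N(Cl)C(=O)N(Cl)C(=O)N1Cl; water, O
Why: Chlorohydrin formation is an electrophilic Markovnikov addition that follows the trans-diaxial rule on the cyclohexene anchored by its equatorial C1' substituent, so chlorine should enter axially at C3' trans to that substituent and water should open at the tertiary C4' from the opposite face.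

Step 12
Reactants: 17 (3S,5R)-5-bromo-3-[(1S,3R,4R)-3-chloro-4-hydroxy-4-methylcyclohexyl]-3-hydroxy-6,6-dimethyloxan-2-one
Product: 19 (3S,5R)-5-bromo-3-[(1S,3S,4S)-3-bromo-4-chloro-4-methylcyclohexyl]-3-hydroxy-6,6-dimethyloxan-2-one, via diaxial tertiary bromide 18 (not isolated)
Conditions: HBr (g), CH2Cl2, −20 °C; then MeNO2, 60 °C
Reagents that add atoms: hydrogen bromide, Br
Why: HBr replaces the tertiary hydroxyl through the β-chloro tertiary cation with axial capture anti to chlorine, and warming in a polar solvent then drives the known diaxial-to-diequatorial 1,2-interchange of vicinal halogens through a halogen-bridged ion pair, which inverts C3' and C4' together and should funnel 18 and any C4' epimer into 19, favoured by the tertiary C–Cl bond and the polar medium.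

Step 13
Reactants: 19 (3S,5R)-5-bromo-3-[(1S,3S,4S)-3-bromo-4-chloro-4-methylcyclohexyl]-3-hydroxy-6,6-dimethyloxan-2-one
Product: 20 (3S,5R)-5-bromo-3-[(1S,3S,4S)-3-bromo-4-chloro-4-methylcyclohexyl]-6,6-dimethyl-2-methylideneoxan-3-ol
Conditions: Cp2TiMe2 (3 equiv), PhMe/THF, 65 °C, dark
Reagents that add atoms: dimethyltitanocene, C[Ti](C)(C1C=CC=C1)C1C=CC=C1
Why: Petasis methylenation turns the lactone carbonyl into the exocyclic enol ether under neutral conditions that should leave the alkyl halides and every stereocentre untouched, the free tertiary hydroxyl only consuming reagent as a titanium alkoxide.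

**Compound list**
1 | but-2-yn-1-ol | CC#CCO | starting material
2 | dimethyl(phenyl)silane | C[SiH](C)c1ccccc1 | starting material
3 | (2E)-3-[dimethyl(phenyl)silyl]but-2-en-1-ol | OC/C=C(\C)[Si](C)(C)c1ccccc1 | intermediate
4 | (2E)-3-[dimethyl(phenyl)silyl]but-2-enal | O=C/C=C(\C)[Si](C)(C)c1ccccc1 | intermediate
5 | ethyl 2-oxo-3-(triphenyl-λ5-phosphanylidene)propanoate | CCOC(=O)C(=O)C=P(c1ccccc1)(c1ccccc1)c1ccccc1 | starting material
6 | ethyl (3E,5E)-6-[dimethyl(phenyl)silyl]-2-oxohepta-3,5-dienoate | CCOC(=O)C(=O)/C=C/C=C(\C)[Si](C)(C)c1ccccc1 | intermediate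
7 | ethyl (2R,3E,5E)-6-[dimethyl(phenyl)silyl]-2-hydroxyhepta-3,5-dienoate | CCOC(=O)[C@H](O)/C=C/C=C(\C)[Si](C)(C)c1ccccc1 | intermediate
8 | chloro(ethenyl)dimethylsilane | C=C[Si](C)(C)Cl | starting material
9 | ethyl (2R,3E,5E)-6-[dimethyl(phenyl)silyl]-2-{[ethenyl(dimethyl)silyl]oxy}hepta-3,5-dienoate | CCOC(=O)[C@H](O[Si](C)(C)C=C)/C=C/C=C(\C)[Si](C)(C)c1ccccc1 | intermediate
10 | ethyl (3R,3aS,6R,7aS)-6-[dimethyl(phenyl)silyl]-1,1,6-trimethyl-1,3,3a,6,7,7a-hexahydro-2,1-benzoxasilole-3-carboxylate | CCOC(=O)[C@@H]1O[Si](C)(C)[C@H]2C[C@@](C)([Si](C)(C)c3ccccc3)C=C[C@@H]12 | intermediate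
11 | ethyl (3R,3aS,7aS)-1,1,6-trimethyl-1,3,3a,4,7,7a-hexahydro-2,1-benzoxasilole-3-carboxylate | CCOC(=O)[C@@H]1O[Si](C)(C)[C@H]2CC(C)=CC[C@@H]12 | intermediate
12 | 1-bromo-3-methylbut-2-ene | CC(C)=CCBr | starting material
13 | ethyl (3S,3aS,7aS)-1,1,6-trimethyl-3-(3-methylbut-2-en-1-yl)-1,3,3a,4,7,7a-hexahydro-2,1-benzoxasilole-3-carboxylate | CCOC(=O)[C@@]1(CC=C(C)C)O[Si](C)(C)[C@H]2CC(C)=CC[C@@H]12 | intermediate
14 | ethyl (2S)-2-hydroxy-5-methyl-2-[(1S)-4-methylcyclohex-3-en-1-yl]hex-4-enoate | CCOC(=O)[C@](O)(CC=C(C)C)[C@H]1CCC(C)=CC1 | intermediate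
15 | (2S)-2-hydroxy-5-methyl-2-[(1S)-4-methylcyclohex-3-en-1-yl]hex-4-enoic acid | OC(=O)[C@](O)(CC=C(C)C)[C@H]1CCC(C)=CC1 | intermediate
16 | (3S,5R)-5-bromo-3-hydroxy-6,6-dimethyl-3-[(1S)-4-methylcyclohex-3-en-1-yl]oxan-2-one | O=C1OC(C)(C)[C@H](Br)C[C@]1(O)[C@H]1CCC(C)=CC1 | intermediate
17 | (3S,5R)-5-bromo-3-[(1S,3R,4R)-3-chloro-4-hydroxy-4-methylcyclohexyl]-3-hydroxy-6,6-dimethyloxan-2-one | O=C1OC(C)(C)[C@H](Br)C[C@]1(O)[C@H]1CC[C@@](C)(O)[C@H](Cl)C1 | intermediate
18 | (3S,5R)-5-bromo-3-[(1S,3R,4R)-4-bromo-3-chloro-4-methylcyclohexyl]-3-hydroxy-6,6-dimethyloxan-2-one | O=C1OC(C)(C)[C@H](Br)C[C@]1(O)[C@H]1CC[C@@](C)(Br)[C@H](Cl)C1 | intermediate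
19 | (3S,5R)-5-bromo-3-[(1S,3S,4S)-3-bromo-4-chloro-4-methylcyclohexyl]-3-hydroxy-6,6-dimethyloxan-2-one | O=C1OC(C)(C)[C@H](Br)C[C@]1(O)[C@H]1CC[C@](C)(Cl)[C@@H](Br)C1 | intermediate
20 | (3S,5R)-5-bromo-3-[(1S,3S,4S)-3-bromo-4-chloro-4-methylcyclohexyl]-6,6-dimethyl-2-methylideneoxan-3-ol | C=C1OC(C)(C)[C@H](Br)C[C@]1(O)[C@H]1CC[C@](C)(Cl)[C@@H](Br)C1 | target

Total step count: 13. Longest linear sequence: 13 steps (1 to 20).

**Steps most likely to fail**

Step 6: the cycloaddition may be too slow, because the diene carries a Z-methyl group on its terminus and the vinylsilane is unactivated. Thermal 1,5-hydrogen shift or incomplete π-facial selectivity could then erode the material, and a facial isomer would have to be removed before step 8. Fallback: the same triene 9 is cyclised through a metallacycle instead of a pericyclic transition state, by a rhodium-catalysed intramolecular [4+2] cycloaddition of an unactivated diene–ene pair ([Rh(cod)Cl]2, AgSbF6, 1,2-dichloroethane, 60 °C). It sets out from 9 and comes back at 10 without any new compound (F0).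

Step 11: electrophilic chlorination may be unselective, because chloronium formation is not reversible. Attack on the wrong alkene face, ene-type allylic chlorination or ether formation by the tertiary hydroxyl could compete. Fallback, setting out from 16: NBS in aqueous acetone (reversible bromonium ion, trans-diaxial opening) should give the bromohydrin (3S,5R)-5-bromo-3-[(1S,3R,4R)-3-bromo-4-hydroxy-4-methylcyclohexyl]-3-hydroxy-6,6-dimethyloxan-2-one F1. DBU in CH2Cl2 closes it to the epoxide (3S,5R)-5-bromo-3-hydroxy-6,6-dimethyl-3-[(1S,3S,6R)-6-methyl-7-oxabicyclo[4.1.0]heptan-3-yl]oxan-2-one F2. LiCl and AcOH in THF open the epoxide at the secondary carbon in the trans-diaxial sense, which comes back at 17.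

Step 12: the halogen interchange may stop at an unfavourable equilibrium, or loss of HBr from the tertiary bromide may outrun it. Fallback, setting out from 16: direct anti addition of BrCl (NBS, Me3SiCl, CH2Cl2, −78 °C) is expected to give 19 as the minor trans adduct beside its trans-diaxial isomer (3S,5R)-5-bromo-3-[(1S,3R,4R)-3-bromo-4-chloro-4-methylcyclohexyl]-3-hydroxy-6,6-dimethyloxan-2-one F3. Compound 19 is separated by chromatography, and F3 is returned to 16 by reductive elimination with zinc dust in acetic acid and resubmitted. The fallback comes back at 19.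

Further compounds
F0 | step 6 | none | none
F1 | step 11 | (3S,5R)-5-bromo-3-[(1S,3R,4R)-3-bromo-4-hydroxy-4-methylcyclohexyl]-3-hydroxy-6,6-dimethyloxan-2-one | O=C1OC(C)(C)[C@H](Br)C[C@]1(O)[C@H]1CC[C@@](C)(O)[C@H](Br)C1
F2 | step 11 | (3S,5R)-5-bromo-3-hydroxy-6,6-dimethyl-3-[(1S,3S,6R)-6-methyl-7-oxabicyclo[4.1.0]heptan-3-yl]oxan-2-one | O=C1OC(C)(C)[C@H](Br)C[C@]1(O)[C@H]1CC[C@@]2(C)O[C@H]2C1
F3 | step 12 | (3S,5R)-5-bromo-3-[(1S,3R,4R)-3-bromo-4-chloro-4-methylcyclohexyl]-3-hydroxy-6,6-dimethyloxan-2-one | O=C1OC(C)(C)[C@H](Br)C[C@]1(O)[C@H]1CC[C@@](C)(Cl)[C@H](Br)C1
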